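The numbers of this flask are invented; the run is a simulation.

At the reading point of this flask, 30 % of the starting material converted, I wanted two apparent orders.

starting material 0.80 M; reagent 2.50 equiv; free catalyst 0.12 mol%

    catalyst intermediate D → free catalyst + product (k1 = 600 h⁻¹)
    starting material + free catalyst ⇌ catalyst intermediate A (K2 = 1.1 L mol⁻¹, k2 = 66 L mol⁻¹ h⁻¹)
    2 catalyst intermediate A ⇌ resting dimer, settled at all times (K3 = 9200 L mol⁻¹)
    catalyst intermediate C → by-product + catalyst intermediate D (k4 = 18 h⁻¹)
    catalyst intermediate A ⇌ catalyst intermediate B (K5 = 2.3, k5 = 43 h⁻¹)
    reagent + catalyst intermediate B → catalyst intermediate C (k6 = 250 L mol⁻¹ h⁻¹)

- apparent order in reagent when 30 % of the starting material are converted (percent change of the rate of making product for one percent more reagent charged)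
- apparent order in free catalyst when 30 % of the starting material are converted (percent change of the rate of making product for one percent more free catalyst charged)

I looked for the crossing at which reagent could take control of the round. It lies at catalyst intermediate B, which has two exits. It falls back to catalyst intermediate A with 18.7 h⁻¹, the forward constant over the equilibrium constant. Or it goes on with reagent, which stands at 1.76 M, and that exit runs at 440 h⁻¹, faster than the way back.

return share = back / (back + onward) = 0.0408

The return share is the fraction of catalyst intermediate B that falls back instead of going on. At fixed c(catalyst intermediate A) the rate carries the factor one minus this share, so the order in c(reagent) there equals the share. One percent more charge raises c(reagent) by 1.14 percent. More turnover also draws catalyst out of catalyst intermediate A, which pulls the other way. I did not reckon these two in, and committed to 0.0408.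

One number was not enough: the share contains no charge of catalyst, and the second order asks for one. With equal flux through each step, the monomeric forms together came to 6.19 times c(catalyst intermediate A). The resting dimer, which stands outside the working round, grows with the square of c(catalyst intermediate A). The balance of catalyst gave c(catalyst intermediate A) = 1.15 × 10⁻⁴ M and a dimer fraction d:

d = 0.255, catalyst order = 1 / (1 + d) = 0.797

The forecast gave 0.04 and 0.8, holding that “a sizeable share of the catalyst is in the resting dimer”. The simulation gave 0.041 and 0.80.

In this flask, catalyst intermediate B left with reagent as charged at 12000 d⁻¹, faster than catalyst intermediate A became it at 1000 d⁻¹. At 2.00 d, catalyst intermediate B held 1.13 % of the catalyst and catalyst intermediate A held 12.0 %. Reckoned at 30 % conversion for the run with twice the reagent, the return share falls to 0.0195, which puts 1.02 on the rate at fixed c(catalyst intermediate A). That run showed a factor of 1.02.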